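**Remark:** the side chain is numbered C1'–C12' outward from chroman C2 (alkenes C3'=C4', C7'=C8', C11'=C12'; carbinol C9'). Commercial (R)-(−)-linalool of high enantiomeric purity is assumed as the source of C2.

## Retrosynthetic overview

1. Sargachromanol C (31) ← desilylation of its 6-O-TIPS ether 30 ← C6'–C7' bond between homoallylic iodide 15 (chroman + C1'–C6') and dioxin 25 (C7'–C12').
2. Enabling feature: the 2-methylallylic alcohol O–C9'–C8'(CH3)=C7'H. Its oxygen is 1,3 to C7', so O(C9') and C7' can be bridged by an acetone ketal carbon into a temporary 4H-1,3-dioxin ring (O1–C2Me2–O3–C4[=C9']–C5[=C8']=C6[=C7']). This cyclic enol ether is lithiated at C6; an invertive copper-mediated 1,2-metallate shift turns the ring-locked geometry (O1 cis to C9') into the E alkene, expels acetone and frees the C9' hydroxyl.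
3. 15 ← (R)-linalool (supplies C2, its methyl, C3, C4, C1'–C5') + dihaloarene 5: sp3–sp2 Suzuki coupling, then Pd-catalysed aryl C–O closure of the pyran ring (tertiary C–O bond never broken); prenyl end → E-enal → 1,3-diene → 9-BBN → iodide.
4. 25 ← 2,2-dimethyl-1,3-dioxan-5-one: RAMP-hydrazone prenylation sets C9'; kinetic enol triflate and methylation install the C8' methyl enol ether.
5. Ring order: dioxane ring purchased → pyran ring of the chroman closed in step 5 (the only ring closure) → dioxin ring opened and lost in step 15.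

Key step: step 15

## Route

Step 1
Reactants: 1 4-amino-3-methylphenol
Product: 2 2-methyl-4-(triisopropylsilyloxy)aniline
Conditions: TIPSCl, imidazole, DMF, 0 °C → rt
Reagents that add atoms: chlorotriisopropylsilane, CC(C)[Si](Cl)(C(C)C)C(C)C
Why: Selective O-silylation of an aminophenol should occur because the phenoxide oxygen is the harder nucleophile and any N-silyl product is hydrolysed on work-up.

Step 2
Reactants: 2 2-methyl-4-(triisopropylsilyloxy)aniline
Product: 3 2-iodo-6-methyl-4-(triisopropylsilyloxy)aniline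
Conditions: N-iodosuccinimide, MeCN, −10 → 0 °C, dark
Reagents that add atoms: N-iodosuccinimide, O=C1CCC(=O)N1I
Why: Electrophilic aromatic iodination should go to the only free position ortho to the amino group, the strongest director, its para position being blocked.

Step 3
Reactants: 3 2-iodo-6-methyl-4-(triisopropylsilyloxy)aniline
Product: 5 2-bromo-1-iodo-3-methyl-5-(triisopropylsilyloxy)benzene, via arenediazonium bromide 4 (not isolated)
Conditions: t-BuONO, CuBr2, MeCN, 0 °C → rt
Reagents that add atoms: CuBr2, [Cu+2].[Br-].[Br-]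
Why: Non-aqueous Sandmeyer bromination (alkyl nitrite/CuBr2) should replace the amino group by bromine without touching the aryl iodide or the silyl ether.

Step 4
Reactants: 6 (R)-(−)-linalool; 5 2-bromo-1-iodo-3-methyl-5-(triisopropylsilyloxy)benzene
Product: 8 (R)-1-[2-bromo-3-methyl-5-(triisopropylsilyloxy)phenyl]-3,7-dimethyloct-6-en-3-ol, via B-alkyl-9-BBN adduct 7 (not isolated)
Conditions: 6, 9-BBN (2.2 equiv), THF, 0 °C → rt; then 5, PdCl2(dppf) (5 mol %), aq. K3PO4, DMF, rt → 40 °C
Reagents that add atoms: none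
Why: 9-BBN should hydroborate only the monosubstituted vinyl group (anti-Markovnikov), and the B-alkyl Suzuki–Miyaura coupling should take place at the C–I bond in preference to the hindered C–Br bond; the carbinol stereocentre is not involved.

Step 5
Reactants: 8 (R)-1-[2-bromo-3-methyl-5-(triisopropylsilyloxy)phenyl]-3,7-dimethyloct-6-en-3-ol
Product: 9 (R)-2,8-dimethyl-2-(4-methylpent-3-en-1-yl)-6-(triisopropylsilyloxy)chromane
Conditions: Pd(OAc)2 (5 mol %), 2-(di-tert-butylphosphino)-1,1'-binaphthyl (6 mol %), Cs2CO3, toluene, 80 °C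
Reagents that add atoms: none
Why: Buchwald-type intramolecular aryl etherification should close the six-membered pyran ring by aryl C–O bond formation; the tertiary alkoxide has no beta-hydrogen on carbon and its C–O bond is not broken, so C2 keeps the (R) configuration of linalool.

Step 6
Reactants: 9 (R)-2,8-dimethyl-2-(4-methylpent-3-en-1-yl)-6-(triisopropylsilyloxy)chromane
Product: 11 (E)-2-methyl-5-[(R)-2,8-dimethyl-6-(triisopropylsilyloxy)chroman-2-yl]pent-2-enal, via allylic alcohol 10 (not isolated)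
Conditions: SeO2 (0.5 equiv), t-BuOOH (3 equiv), salicylic acid (10 mol %), CH2Cl2, rt; filter, then MnO2, CH2Cl2, rt
Reagents that add atoms: selenium dioxide, O=[Se]=O; tert-butyl hydroperoxide, CC(C)(C)OO
Why: SeO2/t-BuOOH allylic oxidation (ene reaction then [2,3] shift) should oxidise the E methyl of the gem-dimethyl alkene selectively, and MnO2 should take the allylic alcohol on to the E enal.

Step 7
Reactants: 11 (E)-2-methyl-5-[(R)-2,8-dimethyl-6-(triisopropylsilyloxy)chroman-2-yl]pent-2-enal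
Product: 12 (R)-2,8-dimethyl-2-[(E)-4-methylhexa-3,5-dien-1-yl]-6-(triisopropylsilyloxy)chromane
Conditions: Ph3PCH3Br, n-BuLi, THF, 0 °C; then 11, 0 °C → rt
Reagents that add atoms: methyltriphenylphosphonium bromide, C[P+](c1ccccc1)(c1ccccc1)c1ccccc1.[Br-]
Why: Wittig methylenation of the enal should give the terminal 1,3-diene without changing the C3'=C4' geometry.

Step 8
Reactants: 12 (R)-2,8-dimethyl-2-[(E)-4-methylhexa-3,5-dien-1-yl]-6-(triisopropylsilyloxy)chromane
Product: 14 (E)-3-methyl-6-[(R)-2,8-dimethyl-6-(triisopropylsilyloxy)chroman-2-yl]hex-3-en-1-ol, via B-alkyl-9-BBN adduct 13 (not isolated)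
Conditions: 9-BBN (1.2 equiv), THF, 0 °C → rt; then aq. NaOH, H2O2, 0 °C
Reagents that add atoms: hydrogen peroxide, OO
Why: Hydroboration–oxidation should occur at the terminal CH2= of the diene only (as in the homogeraniol synthesis from the corresponding triene), leaving the trisubstituted alkene.

Step 9
Reactants: 14 (E)-3-methyl-6-[(R)-2,8-dimethyl-6-(triisopropylsilyloxy)chroman-2-yl]hex-3-en-1-ol
Product: 15 (R)-2-[(E)-6-iodo-4-methylhex-3-en-1-yl]-2,8-dimethyl-6-(triisopropylsilyloxy)chromane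
Conditions: I2, PPh3, imidazole, CH2Cl2, 0 °C → rt
Reagents that add atoms: iodine, II
Why: Appel iodination of a primary alcohol should proceed under neutral conditions that spare the alkene and the aryl silyl ether.

Step 10
Reactants: 16 2,2-dimethyl-1,3-dioxan-5-one; 17 RAMP, (R)-1-amino-2-(methoxymethyl)pyrrolidine
Product: 18 RAMP hydrazone of 2,2-dimethyl-1,3-dioxan-5-one
Conditions: benzene, reflux, water separator
Reagents that add atoms: none
Why: Hydrazone condensation of this ketone with the Enders auxiliary is standard.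

Step 11
Reactants: 18 RAMP hydrazone of 2,2-dimethyl-1,3-dioxan-5-one; 19 prenyl bromide (1-bromo-3-methylbut-2-ene)
Product: 21 RAMP hydrazone of (R)-2,2-dimethyl-4-(3-methylbut-2-en-1-yl)-1,3-dioxan-5-one, via lithium azaenolate 20 (not isolated)
Conditions: t-BuLi, THF, −78 °C; then 19, −100 °C → rt
Reagents that add atoms: none
Why: Enders hydrazone alkylation: the methoxymethyl-chelated lithium azaenolate should be alkylated on the face left open by the auxiliary, and since SAMP is known to give (S)-4-alkyl dioxanones, RAMP should give the (R) centre that becomes C9'.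

Step 12
Reactants: 21 RAMP hydrazone of (R)-2,2-dimethyl-4-(3-methylbut-2-en-1-yl)-1,3-dioxan-5-one
Product: 22 (R)-2,2-dimethyl-4-(3-methylbut-2-en-1-yl)-1,3-dioxan-5-one
Conditions: saturated aq. oxalic acid, Et2O, rt
Reagents that add atoms: water, O
Why: Mild biphasic oxalic acid hydrolysis should cleave the hydrazone without epimerising the alpha centre or opening the acetonide, and returns the auxiliary.

Step 13
Reactants: 22 (R)-2,2-dimethyl-4-(3-methylbut-2-en-1-yl)-1,3-dioxan-5-one
Product: 24 (R)-2,2-dimethyl-4-(3-methylbut-2-en-1-yl)-4H-1,3-dioxin-5-yl trifluoromethanesulfonate, via lithium enolate 23 (not isolated)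
Conditions: LiN(i-Pr)2, THF, −78 °C; then PhNTf2, −78 → 0 °C
Reagents that add atoms: N-phenylbis(trifluoromethanesulfonimide), O=S(=O)(N(c1ccccc1)S(=O)(=O)C(F)(F)F)C(F)(F)F
Why: Kinetic deprotonation should take place at the unsubstituted alpha-CH2 (C6) and not at the substituted C4, and O-triflation then fixes the C5=C6 enol double bond with C4 untouched.

Step 14
Reactants: 24 (R)-2,2-dimethyl-4-(3-methylbut-2-en-1-yl)-4H-1,3-dioxin-5-yl trifluoromethanesulfonate
Product: 25 (R)-2,2,5-trimethyl-4-(3-methylbut-2-en-1-yl)-4H-1,3-dioxine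
Conditions: MeMgBr, Fe(acac)3 (5 mol %), THF/NMP, −30 → 0 °C; basic work-up
Reagents that add atoms: methylmagnesium bromide, C[Mg]Br
Why: Iron-catalysed cross-coupling of an alkenyl triflate with a methyl Grignard reagent should install the C8' methyl under non-acidic conditions that the enol ketal tolerates.

Step 15
Reactants: 15 (R)-2-[(E)-6-iodo-4-methylhex-3-en-1-yl]-2,8-dimethyl-6-(triisopropylsilyloxy)chromane; 25 (R)-2,2,5-trimethyl-4-(3-methylbut-2-en-1-yl)-4H-1,3-dioxine
Product: 30 (5R,6E,10E)-13-[(R)-2,8-dimethyl-6-(triisopropylsilyloxy)chroman-2-yl]-2,6,10-trimethyltrideca-2,6,10-trien-5-ol, via alkyllithium 26 (not isolated), via 6-lithiodioxin 27 (not isolated), via mixed lithium cuprate 28 (not isolated), via ring-opened alkenylcopper 29 (not isolated)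
Conditions: 15, t-BuLi (2.1 equiv), Et2O/pentane, −78 °C; CuBr·SMe2 (1.0 equiv), Me2S/Et2O, −78 → −40 °C; add 27 [from 25 (1.5 equiv), t-BuLi, THF, −78 → 0 °C]; −78 °C → rt; aq. NH4Cl/NH3
Reagents that add atoms: none
Why: Proposed new method: iodine–lithium exchange turns 15 into primary alkyllithium 26, t-BuLi removes the only vinylic C–H next to oxygen (C6 of the dioxin, the future C7') to give 27, and CuBr·SMe2 joins both on monovalent copper as cuprate 28; on warming, the alkyl group should shift from copper to C6 with displacement of ring oxygen O1 (1,2-metallate rearrangement), the ketal alkoxide released loses acetone and frees the C9' oxygen, and protonolysis of the alkenyl–copper bond with retention gives 30. The closest known reaction type is the copper-mediated 1,2-metallate rearrangement of alpha-lithiated 2,3-dihydrofurans, 3,4-dihydro-2H-pyrans and glycals, used for stereodefined alkenes in isoprenoid chains, and alpha-lithiation of cyclic enol ethers (4H-1,3-dioxins included) is established; what is new is the 1,3-dioxin (cyclic enol ketal) as substrate, whose leaving oxygen should be a better nucleofuge than a simple alkoxide. No ring is closed (the temporary dioxin ring is opened and its C2 bridge leaves as acetone) and no stereocentre is formed; C9' comes from step 11 and none of its bonds is broken. The E geometry of C7'=C8' is controlled by the ring: O1 is necessarily cis to C4 (C9'), the migrating carbon enters C6 with inversion and so ends trans to C9' and cis to the C8' methyl, while copper moves to the C9' side and is replaced by hydrogen. The step needs lithiation at C6 and not at the allylic C4–H or a methyl group, which oxygen-assisted kinetic acidity of the vinylic C–H with t-BuLi at low temperature should secure, and migration of the alkyl ligand only, which is secured because only the alkenyl ligand carries the alpha leaving group. The dioxin partner is used in excess so that the valuable alkyl ligand is consumed.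

Step 16
Reactants: 30 (5R,6E,10E)-13-[(R)-2,8-dimethyl-6-(triisopropylsilyloxy)chroman-2-yl]-2,6,10-trimethyltrideca-2,6,10-trien-5-ol
Product: 31 sargachromanol C, (R)-2-[(3E,7E,9R)-9-hydroxy-4,8,12-trimethyltrideca-3,7,11-trien-1-yl]-2,8-dimethylchroman-6-ol
Conditions: Bu4NF, THF, 0 °C, argon; aq. NH4Cl
Reagents that add atoms: none
Why: Fluoride cleavage of the aryl silyl ether should free the phenol under conditions that leave the allylic alcohol and the three alkenes unchanged.

## Compound list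

1 | 4-amino-3-methylphenol | Cc1cc(O)ccc1N | starting material
2 | 2-methyl-4-(triisopropylsilyloxy)aniline | Cc1cc(O[Si](C(C)C)(C(C)C)C(C)C)ccc1N | intermediate
3 | 2-iodo-6-methyl-4-(triisopropylsilyloxy)aniline | Cc1cc(O[Si](C(C)C)(C(C)C)C(C)C)cc(I)c1N | intermediate
4 | 2-iodo-6-methyl-4-(triisopropylsilyloxy)benzenediazonium bromide | Cc1cc(O[Si](C(C)C)(C(C)C)C(C)C)cc(I)c1[N+]#N.[Br-] | intermediate (not isolated)
5 | 2-bromo-1-iodo-3-methyl-5-(triisopropylsilyloxy)benzene | Cc1cc(O[Si](C(C)C)(C(C)C)C(C)C)cc(I)c1Br | intermediate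
6 | (R)-(−)-linalool, (R)-3,7-dimethylocta-1,6-dien-3-ol | C=C[C@](C)(O)CCC=C(C)C | starting material
7 | (S)-1-(9-borabicyclo[3.3.1]nonan-9-yl)-3,7-dimethyloct-6-en-3-ol | CC(C)=CCC[C@@](C)(O)CCB1C2CCCC1CCC2 | intermediate (not isolated)
8 | (R)-1-[2-bromo-3-methyl-5-(triisopropylsilyloxy)phenyl]-3,7-dimethyloct-6-en-3-ol | CC(C)=CCC[C@@](C)(O)CCc1cc(O[Si](C(C)C)(C(C)C)C(C)C)cc(C)c1Br | intermediate
9 | (R)-2,8-dimethyl-2-(4-methylpent-3-en-1-yl)-6-(triisopropylsilyloxy)chromane | CC(C)=CCC[C@]1(C)CCc2cc(O[Si](C(C)C)(C(C)C)C(C)C)cc(C)c2O1 | intermediate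
10 | (E)-2-methyl-5-[(R)-2,8-dimethyl-6-(triisopropylsilyloxy)chroman-2-yl]pent-2-en-1-ol | OC/C(C)=C/CC[C@]1(C)CCc2cc(O[Si](C(C)C)(C(C)C)C(C)C)cc(C)c2O1 | intermediate (not isolated)
11 | (E)-2-methyl-5-[(R)-2,8-dimethyl-6-(triisopropylsilyloxy)chroman-2-yl]pent-2-enal | O=C/C(C)=C/CC[C@]1(C)CCc2cc(O[Si](C(C)C)(C(C)C)C(C)C)cc(C)c2O1 | intermediate
12 | (R)-2,8-dimethyl-2-[(E)-4-methylhexa-3,5-dien-1-yl]-6-(triisopropylsilyloxy)chromane | C=C/C(C)=C/CC[C@]1(C)CCc2cc(O[Si](C(C)C)(C(C)C)C(C)C)cc(C)c2O1 | intermediate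
13 | 9-{(E)-3-methyl-6-[(R)-2,8-dimethyl-6-(triisopropylsilyloxy)chroman-2-yl]hex-3-en-1-yl}-9-borabicyclo[3.3.1]nonane | B1(CC/C(C)=C/CC[C@]2(C)CCc3cc(O[Si](C(C)C)(C(C)C)C(C)C)cc(C)c3O2)C2CCCC1CCC2 | intermediate (not isolated)
14 | (E)-3-methyl-6-[(R)-2,8-dimethyl-6-(triisopropylsilyloxy)chroman-2-yl]hex-3-en-1-ol | OCC/C(C)=C/CC[C@]1(C)CCc2cc(O[Si](C(C)C)(C(C)C)C(C)C)cc(C)c2O1 | intermediate
15 | (R)-2-[(E)-6-iodo-4-methylhex-3-en-1-yl]-2,8-dimethyl-6-(triisopropylsilyloxy)chromane | ICC/C(C)=C/CC[C@]1(C)CCc2cc(O[Si](C(C)C)(C(C)C)C(C)C)cc(C)c2O1 | intermediate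
16 | 2,2-dimethyl-1,3-dioxan-5-one | CC1(C)OCC(=O)CO1 | starting material
17 | RAMP, (R)-1-amino-2-(methoxymethyl)pyrrolidine | COC[C@H]1CCCN1N | starting material
18 | RAMP hydrazone of 2,2-dimethyl-1,3-dioxan-5-one | CC1(C)OCC(=NN2CCC[C@@H]2COC)CO1 | intermediate
19 | prenyl bromide, 1-bromo-3-methylbut-2-ene | CC(C)=CCBr | starting material
20 | lithium azaenolate of 18 | [Li]N(N1CCC[C@@H]1COC)C1=COC(C)(C)OC1 | intermediate (not isolated)
21 | RAMP hydrazone of (R)-2,2-dimethyl-4-(3-methylbut-2-en-1-yl)-1,3-dioxan-5-one | CC(C)=CC[C@H]1OC(C)(C)OCC1=NN1CCC[C@@H]1COC | intermediate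
22 | (R)-2,2-dimethyl-4-(3-methylbut-2-en-1-yl)-1,3-dioxan-5-one | CC(C)=CC[C@H]1OC(C)(C)OCC1=O | intermediate
23 | lithium enolate of 22 (C5=C6) | CC(C)=CC[C@H]1OC(C)(C)OC=C1O[Li] | intermediate (not isolated)
24 | (R)-2,2-dimethyl-4-(3-methylbut-2-en-1-yl)-4H-1,3-dioxin-5-yl trifluoromethanesulfonate | CC(C)=CC[C@H]1OC(C)(C)OC=C1OS(=O)(=O)C(F)(F)F | intermediate
25 | (R)-2,2,5-trimethyl-4-(3-methylbut-2-en-1-yl)-4H-1,3-dioxine | CC(C)=CC[C@H]1OC(C)(C)OC=C1C | intermediate
26 | alkyllithium from 15, {(E)-3-methyl-6-[(R)-2,8-dimethyl-6-(triisopropylsilyloxy)chroman-2-yl]hex-3-en-1-yl}lithium | [Li]CC/C(C)=C/CC[C@]1(C)CCc2cc(O[Si](C(C)C)(C(C)C)C(C)C)cc(C)c2O1 | intermediate (not isolated)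
27 | (R)-6-lithio-2,2,5-trimethyl-4-(3-methylbut-2-en-1-yl)-4H-1,3-dioxine | CC(C)=CC[C@H]1OC(C)(C)OC([Li])=C1C | intermediate (not isolated)
28 | lithium alkyl(dioxin-6-yl)cuprate from 26 and 27 | [Li+].CC(C)=CC[C@H]1OC(C)(C)OC([Cu-]CC/C(C)=C/CC[C@]2(C)CCc3cc(O[Si](C(C)C)(C(C)C)C(C)C)cc(C)c3O2)=C1C | intermediate (not isolated)
29 | ring-opened alkenylcopper, lithium hemiketal alkoxide at the C9' oxygen, copper on C7' cis to C9' | CC(C)=CC[C@@H](OC(C)(C)O[Li])/C(C)=C(\[Cu])CC/C(C)=C/CC[C@]1(C)CCc2cc(O[Si](C(C)C)(C(C)C)C(C)C)cc(C)c2O1 | intermediate (not isolated)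
30 | (5R,6E,10E)-13-[(R)-2,8-dimethyl-6-(triisopropylsilyloxy)chroman-2-yl]-2,6,10-trimethyltrideca-2,6,10-trien-5-ol | CC(C)=CC[C@@H](O)/C(C)=C/CC/C(C)=C/CC[C@]1(C)CCc2cc(O[Si](C(C)C)(C(C)C)C(C)C)cc(C)c2O1 | intermediate
31 | sargachromanol C | CC(C)=CC[C@@H](O)/C(C)=C/CC/C(C)=C/CC[C@]1(C)CCc2cc(O)cc(C)c2O1 | target

## Step count and risks

Total step count: 16. Longest linear sequence: 11 steps (steps 1–9, 15, 16).

**Risk 1, step 15.** Metalation of 25 may occur at the allylic C4–H instead of C6, or the mixed cuprate may fail to rearrange before it decomposes, so that only the reduced side chain is recovered on quench. The fallback uses the known B-alkyl Suzuki–Miyaura coupling; it sets out from alkylborane 13 (made from diene 12 as in step 8 but not oxidised) and comes back at 30.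
- 4-Methylpent-3-enoic acid is converted with carbonyldiimidazole and N,O-dimethylhydroxylamine hydrochloride into N-methoxy-N,4-dimethylpent-3-enamide F1.
- LiC≡CSiMe3 (THF, −78 °C) gives 6-methyl-1-(trimethylsilyl)hept-5-en-1-yn-3-one F2.
- Transfer hydrogenation with RuCl[(R,R)-TsDPEN](p-cymene) in i-PrOH should give (R)-6-methyl-1-(trimethylsilyl)hept-5-en-1-yn-3-ol F3.
- K2CO3 in MeOH gives (R)-6-methylhept-5-en-1-yn-3-ol F4.
- Zirconium-catalysed methylalumination (Me3Al, Cp2ZrCl2, CH2Cl2), then I2, gives (3R,1E)-1-iodo-2,6-dimethylhepta-1,5-dien-3-ol F5.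
- Coupling of 13 with F5 (PdCl2(dppf), AsPh3, Cs2CO3, DMF/THF/H2O, rt) should give 30 with retention of the alkene geometry.

**Risk 2, step 5.** Oxidative addition into the electron-rich, doubly ortho-substituted C–Br bond may be too slow, so that hydrodebromination or loss of the silyl group outruns C–O reductive elimination. The fallback closes the ring oxidatively through a quinone ketal, again without breaking the tertiary C–O bond; it sets out from borane 7 and comes back at 9.
- 4-Methoxy-2-methylphenol is brominated (N-bromosuccinimide) to 2-bromo-4-methoxy-6-methylphenol F6 and methylated (MeI, K2CO3) to 1-bromo-2,5-dimethoxy-3-methylbenzene F7.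
- Suzuki coupling of 7 with F7 (Pd(OAc)2, SPhos, K3PO4) gives (R)-1-(2,5-dimethoxy-3-methylphenyl)-3,7-dimethyloct-6-en-3-ol F8.
- (NH4)2Ce(NO3)6 in MeCN/H2O gives (R)-2-(3-hydroxy-3,7-dimethyloct-6-en-1-yl)-6-methyl-1,4-benzoquinone F9.
- HC(OMe)3, MeOH and pyridinium p-toluenesulfonate give the cyclic ketal (2R)-8a-methoxy-2,8-dimethyl-2-(4-methylpent-3-en-1-yl)-3,4-dihydro-2H-chromen-6(8aH)-one F10.
- Reduction with ascorbic acid, as known for 8a-alkoxytocopherones, should give (R)-2,8-dimethyl-2-(4-methylpent-3-en-1-yl)chroman-6-ol F11.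
- TIPSCl/imidazole returns 9.

**Risk 3, step 13.** Enolisation toward the substituted C4 would give the regioisomeric enol triflate and erode the C9' configuration. The fallback avoids any enolate; it sets out from ketone 22 and comes back at 25.
- Wittig methylenation (Ph3P=CH2, THF, −78 → 0 °C) gives (R)-2,2-dimethyl-5-methylidene-4-(3-methylbut-2-en-1-yl)-1,3-dioxane F12.
- Metal-hydride-catalysed migration of the exocyclic double bond toward the unsubstituted C6 (RuClH(CO)(PPh3)3, toluene, 80 °C), the known route from 5-methylene-1,3-dioxanes to 5-methyl-4H-1,3-dioxins, should give 25.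

## Further compounds

F1 | step 15 | N-methoxy-N,4-dimethylpent-3-enamide | CC(C)=CCC(=O)N(C)OC
F2 | step 15 | 6-methyl-1-(trimethylsilyl)hept-5-en-1-yn-3-one | CC(C)=CCC(=O)C#C[Si](C)(C)C
F3 | step 15 | (R)-6-methyl-1-(trimethylsilyl)hept-5-en-1-yn-3-ol | CC(C)=CC[C@@H](O)C#C[Si](C)(C)C
F4 | step 15 | (R)-6-methylhept-5-en-1-yn-3-ol | CC(C)=CC[C@@H](O)C#C
F5 | step 15 | (3R,1E)-1-iodo-2,6-dimethylhepta-1,5-dien-3-ol | CC(C)=CC[C@@H](O)/C(C)=C/I
F6 | step 5 | 2-bromo-4-methoxy-6-methylphenol | COc1cc(C)c(O)c(Br)c1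
F7 | step 5 | 1-bromo-2,5-dimethoxy-3-methylbenzene | COc1cc(C)c(OC)c(Br)c1
F8 | step 5 | (R)-1-(2,5-dimethoxy-3-methylphenyl)-3,7-dimethyloct-6-en-3-ol | COc1cc(C)c(OC)c(CC[C@](C)(O)CCC=C(C)C)c1
F9 | step 5 | (R)-2-(3-hydroxy-3,7-dimethyloct-6-en-1-yl)-6-methyl-1,4-benzoquinone | CC(C)=CCC[C@@](C)(O)CCC1=CC(=O)C=C(C)C1=O
F10 | step 5 | (2R)-8a-methoxy-2,8-dimethyl-2-(4-methylpent-3-en-1-yl)-3,4-dihydro-2H-chromen-6(8aH)-one | CC(C)=CCC[C@]1(C)CCC2=CC(=O)C=C(C)C2(OC)O1
F11 | step 5 | (R)-2,8-dimethyl-2-(4-methylpent-3-en-1-yl)chroman-6-ol | CC(C)=CCC[C@]1(C)CCc2cc(O)cc(C)c2O1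
F12 | step 13 | (R)-2,2-dimethyl-5-methylidene-4-(3-methylbut-2-en-1-yl)-1,3-dioxane | CC(C)=CC[C@H]1OC(C)(C)OCC1=C
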